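The flavone is disconnected across ring A: C4a–C5 and C8–C8a are the last skeletal bonds made, so ring C is assembled first as a monocyclic 2-aryl-3-acetoxy-5-bromo-4-pyranone by site-selective cross-coupling. Two features make this possible: O5 and O7 sit meta to each other on ring A, exactly like the two oxygens of a diene made from methyl acetoacetate, and the ring-fusion bond C4a–C8a is nothing other than C5–C6 of the pyranone. One operation should forge both bonds, close ring A and aromatise it to the free 5,7-diol, bromine supplying the oxidation level. Debenzylation and trisulfation of O7, O3′ and O4′ finish the synthesis.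

Key step: step 7

Remark on the chemistry: the target has no stereogenic element, so it is one achiral compound and no enantiocontrol is needed. It is drawn as the free tris(hydrogen sulfate) and step 9 should deliver it in that form after proton exchange; storage as a salt is advisable.

Step 1
Reactants: 1 3-hydroxy-4H-pyran-4-one
Product: 2 3-hydroxy-2-iodo-4H-pyran-4-one
Conditions: NIS (1.05 equiv), MeCN, 0 → 20 °C, dark
Reagents that add atoms: N-iodosuccinimide (NIS), O=C1CCC(=O)N1I
Why: Electrophilic iodination of an enol (phenol-type ortho substitution): the 3-hydroxyl activates only the adjacent C2, so NIS should iodinate there and leave C5 and C6 untouched.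

Step 2
Reactants: 2 3-hydroxy-2-iodo-4H-pyran-4-one
Product: 3 2-iodo-4-oxo-4H-pyran-3-yl acetate
Conditions: Ac2O, pyridine, CH2Cl2, 0 → 20 °C
Reagents that add atoms: acetic anhydride, CC(=O)OC(C)=O
Why: Standard O-acetylation of an acidic enol, which installs the ester the target needs at C3 and removes the enol reactivity of C2=C3 before bromination.

Step 3
Reactants: 3 2-iodo-4-oxo-4H-pyran-3-yl acetate
Product: 5 5-bromo-2-iodo-4-oxo-4H-pyran-3-yl acetate, via dibromide adduct 4 (not isolated)
Conditions: Br2 (1.05 equiv), CH2Cl2, 0 °C; then Et3N (1.2 equiv), 0 °C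
Reagents that add atoms: bromine, BrBr
Why: Bromine addition across the vinylogous-ester C5=C6 bond followed by E1cB dehydrobromination (acidic H5, bromide leaving from the oxygen-bearing C6) is the usual entry to 3-bromo-4-pyranones and 3-bromochromones and can only give the 5-bromide, while the fully substituted, acceptor-flanked C2=C3 bond should not add bromine.

Step 4
Reactants: 5 5-bromo-2-iodo-4-oxo-4H-pyran-3-yl acetate; 6 3,4-bis(benzyloxy)phenylboronic acid (1.05 equiv)
Product: 7 2-[3,4-bis(benzyloxy)phenyl]-5-bromo-4-oxo-4H-pyran-3-yl acetate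
Conditions: Pd(PPh3)4 (5 mol %), anhydrous K3PO4 (2 equiv), 1,4-dioxane, 50 °C
Reagents that add atoms: none
Why: Suzuki–Miyaura coupling in which oxidative addition should occur at the weaker C2–I bond (β-carbon of the enone, next to the ring oxygen) well before the C5–Br bond, and anhydrous phosphate is chosen so that the enol acetate is not hydrolysed.

Step 5
Reactants: 8 methyl acetoacetate
Product: 9 methyl 3-(trimethylsilyloxy)but-2-enoate (E/Z mixture, used as such)
Conditions: TMSCl, Et3N, hexane, 20 °C; filter, distil
Reagents that add atoms: chlorotrimethylsilane, C[Si](C)(C)Cl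
Why: O-silylation of the enol form of a β-keto ester with TMSCl and triethylamine, the established first stage of the preparation of the acetoacetate-derived bis(silyloxy)diene.

Step 6
Reactants: 9 methyl 3-(trimethylsilyloxy)but-2-enoate
Product: 10 1-methoxy-1,3-bis(trimethylsilyloxy)buta-1,3-diene (1Z drawn)
Conditions: LDA (1.1 equiv), THF, −78 °C; TMSCl, −78 → 0 °C; distil
Reagents that add atoms: chlorotrimethylsilane, C[Si](C)(C)Cl
Why: Kinetic γ-deprotonation with LDA gives the extended ester dienolate, which TMSCl traps on oxygen (silyl ketene acetal formation), and the C1=C2 geometry of the diene is of no consequence later.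

Step 7
Reactants: 7 2-[3,4-bis(benzyloxy)phenyl]-5-bromo-4-oxo-4H-pyran-3-yl acetate; 10 1-methoxy-1,3-bis(trimethylsilyloxy)buta-1,3-diene (2 equiv)
Product: 13 3′,4′-di-O-benzylquercetin 3-acetate (2-[3,4-bis(benzyloxy)phenyl]-5,7-dihydroxy-4-oxo-4H-chromen-3-yl acetate), via silyloxypyrylium triflate 11 (not isolated), via bromo tetrahydrochromenone adduct 12 (not isolated)
Conditions: TMSOTf (1.2 equiv), CH2Cl2, 0 °C; 10, −78 → 20 °C; Et3N (4 equiv), 20 °C; aq. NH4Cl/THF work-up
Reagents that add atoms: none
Why: Proposed new method: TMSOTf silylates the C4 carbonyl to pyrylium 11, whose free α-position C6 (made more electrophilic by the neighbouring bromine) should accept the nucleophilic CH2 terminus of 10, and the α-bromo silyl enol ether generated at C4=C5 then attacks the silylated ester carbon of the side chain to give 12, a polarity-matched stepwise [4+2]. Triethylamine then removes HBr across C4a–C8a, methoxytrimethylsilane leaves from C5 and mild aqueous acid cleaves the aryl silyl ethers, so the new ring aromatises to the 5,7-diol. The closest known reaction types are the regioselective benzannulation of 1-alkoxy-1,3-bis(silyloxy)dienes with 2-haloquinones and the silyl triflate-mediated conjugate addition of silyl enol ethers to 4-pyranones and chromones. Ring A is closed by a 6-exo-trig attack of the enol silane carbon on the exocyclic C=O+ of the activated ester, which completes the six-membered carbocycle. No stereocentre is created in the product, the three sp3 carbons of 12 being transient. The step needs the diene terminus at pyranone C6 and the ester carbon at C5: the first is secured because C6 is the only unsubstituted β-carbon (C2 carries the aryl group), the second because after the first bond only the bromine-bearing C5 is nucleophilic and lies six atoms from the ester carbon, while the 3-acetate and the benzyl ethers are spectators.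

Step 8
Reactants: 13 3′,4′-di-O-benzylquercetin 3-acetate
Product: 14 quercetin 3-acetate (2-(3,4-dihydroxyphenyl)-5,7-dihydroxy-4-oxo-4H-chromen-3-yl acetate)
Conditions: H2 (1 atm), 10% Pd/C, THF–EtOAc, 20 °C
Reagents that add atoms: none
Why: Catalytic hydrogenolysis of aryl benzyl ethers, run in aprotic solvent so that the 3-acetate is not transesterified; the tetrasubstituted chromone C2=C3 bond is not reduced under these conditions.

Step 9
Reactants: 14 quercetin 3-acetate
Product: 15 target
Conditions: SO3·pyridine (8 equiv), DMF, 20 → 40 °C; then Dowex 50W (H+), H2O, 0 °C; freeze-dry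
Reagents that add atoms: sulfur trioxide–pyridine complex, O=S(=O)([O-])[n+]1ccccc1
Why: O-sulfation of phenols with an amine–sulfur trioxide complex: the three unchelated hydroxyls at C7, C3′ and C4′ react, whereas the 5-hydroxyl, hydrogen-bonded to the C4 carbonyl, is the least nucleophilic and should stay free, and the aprotic medium spares the acetate.

Compound list
1 | 3-hydroxy-4H-pyran-4-one | O=c1ccocc1O | starting material
2 | 3-hydroxy-2-iodo-4H-pyran-4-one | O=c1ccoc(I)c1O | intermediate
3 | 2-iodo-4-oxo-4H-pyran-3-yl acetate | CC(=O)Oc1c(I)occc1=O | intermediate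
4 | 5,6-dibromo-2-iodo-4-oxo-5,6-dihydro-4H-pyran-3-yl acetate (formed in situ, racemic, relative configuration immaterial) | CC(=O)OC1=C(I)OC(Br)C(Br)C1=O | intermediate
5 | 5-bromo-2-iodo-4-oxo-4H-pyran-3-yl acetate | CC(=O)Oc1c(I)occ(Br)c1=O | intermediate
6 | 3,4-bis(benzyloxy)phenylboronic acid | OB(O)c1ccc(OCc2ccccc2)c(OCc2ccccc2)c1 | starting material
7 | 2-[3,4-bis(benzyloxy)phenyl]-5-bromo-4-oxo-4H-pyran-3-yl acetate | CC(=O)Oc1c(-c2ccc(OCc3ccccc3)c(OCc3ccccc3)c2)occ(Br)c1=O | intermediate
8 | methyl acetoacetate | COC(=O)CC(C)=O | starting material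
9 | methyl 3-(trimethylsilyloxy)but-2-enoate (E/Z mixture) | COC(=O)C=C(C)O[Si](C)(C)C | intermediate
10 | 1-methoxy-1,3-bis(trimethylsilyloxy)buta-1,3-diene (1Z drawn) | CO/C(O[Si](C)(C)C)=C/C(=C)O[Si](C)(C)C | intermediate
11 | 3-acetoxy-2-[3,4-bis(benzyloxy)phenyl]-5-bromo-4-(trimethylsilyloxy)pyrylium trifluoromethanesulfonate (formed in situ) | CC(=O)Oc1c(-c2ccc(OCc3ccccc3)c(OCc3ccccc3)c2)[o+]cc(Br)c1O[Si](C)(C)C.[O-]S(=O)(=O)C(F)(F)F | intermediate
12 | 2-[3,4-bis(benzyloxy)phenyl]-4a-bromo-5-methoxy-4-oxo-5,7-bis(trimethylsilyloxy)-4a,5,8,8a-tetrahydro-4H-chromen-3-yl acetate (formed in situ, diastereomer mixture, all sp3 centres lost on aromatisation) | CC(=O)OC1=C(c2ccc(OCc3ccccc3)c(OCc3ccccc3)c2)OC2CC(O[Si](C)(C)C)=CC(OC)(O[Si](C)(C)C)C2(Br)C1=O | intermediate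
13 | 3′,4′-di-O-benzylquercetin 3-acetate | CC(=O)Oc1c(-c2ccc(OCc3ccccc3)c(OCc3ccccc3)c2)oc2cc(O)cc(O)c2c1=O | intermediate
14 | quercetin 3-acetate | CC(=O)Oc1c(-c2ccc(O)c(O)c2)oc2cc(O)cc(O)c2c1=O | intermediate
15 | target | CC(=O)Oc1c(-c2ccc(OS(=O)(=O)O)c(OS(=O)(=O)O)c2)oc2cc(OS(=O)(=O)O)cc(O)c2c1=O | target

Total step count: 9. Longest linear sequence: 7 steps (steps 1, 2, 3, 4, 7, 8, 9); steps 5 and 6 form the two-step diene branch.

Steps most likely to fail

Step 7 (Proposed new method). The first C–C bond may form without ring closure. The pyran ring could then open by β-elimination of its oxygen, or the bromine could be removed by halophilic attack, so that aromatisation to the 5,7-diol does not occur. The fallback buys the A ring instead of building it; it sets out from boronic acid 6 and comes back at 13, using only known reaction types. Commercial 5,7-dihydroxy-4H-chromen-4-one would be protected (NaH, MOMCl, DMF) as 5,7-bis(methoxymethoxy)-4H-chromen-4-one F1. Palladium(II)-catalysed conjugate addition of 6 (Pd(OCOCF3)2, 2,2′-bipyridine, aqueous DCE, 60 °C) should give racemic 2-[3,4-bis(benzyloxy)phenyl]-5,7-bis(methoxymethoxy)chroman-4-one F2. Dehydrogenation with I2 in pyridine at 90 °C should give the flavone 2-[3,4-bis(benzyloxy)phenyl]-5,7-bis(methoxymethoxy)-4H-chromen-4-one F3. Epoxidation of its C2=C3 bond with dimethyldioxirane and acid-catalysed opening should give the flavonol 2-[3,4-bis(benzyloxy)phenyl]-3-hydroxy-5,7-bis(methoxymethoxy)-4H-chromen-4-one F4. Ac2O/pyridine converts this into 2-[3,4-bis(benzyloxy)phenyl]-5,7-bis(methoxymethoxy)-4-oxo-4H-chromen-3-yl acetate F5, and TFA in CH2Cl2 removes both MOM groups to reach 13.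

Step 9. The second sulfation of the catechol may stall next to the first anionic sulfate. Forcing it may bring in sulfation at O5, loss of the acetate, or loss of sulfate during acidic isolation. The fallback stages the sulfation; it sets out from 13 and comes back at 15. In 13 only the 7-hydroxyl is unchelated, so SO3·pyridine (1.5 equiv, DMF, 20 °C) and sodium exchange should give 3′,4′-di-O-benzylquercetin 3-acetate 7-O-sulfate sodium salt F6. Hydrogenolysis (H2, Pd/C, THF–H2O) should give quercetin 3-acetate 7-O-sulfate sodium salt F7. With only the catechol and the chelated 5-OH left, excess SO3·pyridine can be applied to O3′ and O4′, and proton exchange gives 15.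

Step 4. The enol acetate may be cleaved by the basic coupling medium, and the free enolate may slow transmetalation; selectivity for iodide over bromide may also erode and lead to double arylation. The fallback replaces the acetate by a base-stable ether for the halogenation and coupling; it sets out from 2 and comes back at 7. MOMCl/i-Pr2NEt should give 2-iodo-3-(methoxymethoxy)-4H-pyran-4-one F8. Br2 then Et3N should give 5-bromo-2-iodo-3-(methoxymethoxy)-4H-pyran-4-one F9. Suzuki–Miyaura coupling with 6 under ordinary aqueous carbonate conditions (Pd(PPh3)4, Na2CO3, DME–H2O, 40 °C) should give 2-[3,4-bis(benzyloxy)phenyl]-5-bromo-3-(methoxymethoxy)-4H-pyran-4-one F10. Aqueous HCl in THF should free 2-[3,4-bis(benzyloxy)phenyl]-5-bromo-3-hydroxy-4H-pyran-4-one F11, and Ac2O/pyridine gives 7.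

Further compounds
F1 | step 7 | 5,7-bis(methoxymethoxy)-4H-chromen-4-one | O=c1ccoc2cc(OCOC)cc(OCOC)c12
F2 | step 7 | 2-[3,4-bis(benzyloxy)phenyl]-5,7-bis(methoxymethoxy)chroman-4-one (racemic) | O=C1CC(c2ccc(OCc3ccccc3)c(OCc3ccccc3)c2)Oc2cc(OCOC)cc(OCOC)c12
F3 | step 7 | 2-[3,4-bis(benzyloxy)phenyl]-5,7-bis(methoxymethoxy)-4H-chromen-4-one | O=c1cc(-c2ccc(OCc3ccccc3)c(OCc3ccccc3)c2)oc2cc(OCOC)cc(OCOC)c12
F4 | step 7 | 2-[3,4-bis(benzyloxy)phenyl]-3-hydroxy-5,7-bis(methoxymethoxy)-4H-chromen-4-one | O=c1c(O)c(-c2ccc(OCc3ccccc3)c(OCc3ccccc3)c2)oc2cc(OCOC)cc(OCOC)c12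
F5 | step 7 | 2-[3,4-bis(benzyloxy)phenyl]-5,7-bis(methoxymethoxy)-4-oxo-4H-chromen-3-yl acetate | CC(=O)Oc1c(-c2ccc(OCc3ccccc3)c(OCc3ccccc3)c2)oc2cc(OCOC)cc(OCOC)c2c1=O
F6 | step 9 | 3′,4′-di-O-benzylquercetin 3-acetate 7-O-sulfate sodium salt | CC(=O)Oc1c(-c2ccc(OCc3ccccc3)c(OCc3ccccc3)c2)oc2cc(OS(=O)(=O)[O-])cc(O)c2c1=O.[Na+]
F7 | step 9 | quercetin 3-acetate 7-O-sulfate sodium salt | CC(=O)Oc1c(-c2ccc(O)c(O)c2)oc2cc(OS(=O)(=O)[O-])cc(O)c2c1=O.[Na+]
F8 | step 4 | 2-iodo-3-(methoxymethoxy)-4H-pyran-4-one | COCOc1c(I)occc1=O
F9 | step 4 | 5-bromo-2-iodo-3-(methoxymethoxy)-4H-pyran-4-one | COCOc1c(I)occ(Br)c1=O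
F10 | step 4 | 2-[3,4-bis(benzyloxy)phenyl]-5-bromo-3-(methoxymethoxy)-4H-pyran-4-one | COCOc1c(-c2ccc(OCc3ccccc3)c(OCc3ccccc3)c2)occ(Br)c1=O
F11 | step 4 | 2-[3,4-bis(benzyloxy)phenyl]-5-bromo-3-hydroxy-4H-pyran-4-one | O=c1c(Br)coc(-c2ccc(OCc3ccccc3)c(OCc3ccccc3)c2)c1O
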